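**Plan**

1. Retrosynthetic cuts, in order: (a) the α-methyl of the ring-fused lactone goes back to an exocyclic methylene; (b) two bonds of the cyclohexene ring are cut at once, pyrrole α-carbon to azepine methine and O-bearing CH to pyrrolylic CH, together with the lactone acyl C–O bond. This formal (3+3) disconnection opens the azepine, the carbocycle and the fused lactone to a pyrrole that carries only the side-chain lactone; (c) the enal C=C (cross-metathesis), the allylboronate arm (from a pyrrole-3-carbaldehyde) and the side-chain lactone (from a pyrrole-2-carbaldehyde).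
2. Enabling feature: the three ring carbons azepine-CH, CH(Et) and CH–O are the β-, α- and carbonyl carbons of an α-ethyl enal (a 1,3-dielectrophile). The pyrrole α-carbon and the pyrrolylic lactone β-carbon form a 1,3-dinucleophile once that carbon is the γ-terminus of a 2-(methoxycarbonyl)allylboronate on the pyrrole. The γ-butyrolactone fused at exactly these carbons is what such an allylboration leaves behind.
3. Forward order: bought pyrrole → N-tether → side-chain lactone → allylboronate arm → enal → one-flask closure of azepine, cyclohexene and fused lactone → hydrogenation.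
4. Stereochemistry: side-chain carbinol from a catalytic asymmetric chromium allylation, its methyl from enolate protonation anti to the pyrrole; azepine methine from a chiral primary-amine (iminium) catalyst; the ethyl-, oxygen- and pyrrolyl-bearing ring carbons relayed from it through the chair transition state of the allylboration; the fused-lactone methyl from hydrogenation on the convex face.

Key step: step 9

Assumption: the chiral chromium ligand (step 2) is taken to give the configuration drawn; if the sense of induction is opposite, the antipodal ligand is used. The cinchona amine (step 9) that gives the configuration drawn is chosen by trial.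

**Route**

Step 1
Reactants: 1 4-iodo-1H-pyrrole-2-carbaldehyde; 2 6-bromohex-1-ene
Product: 3 1-(hex-5-en-1-yl)-4-iodo-1H-pyrrole-2-carbaldehyde
Conditions: K2CO3, DMF, 60 °C
Reagents that add atoms: none
Why: The N–H of a 2-formylpyrrole is acidic enough for carbonate-mediated SN2 N-alkylation with the primary bromide; no stereocentre is formed.

Step 2
Reactants: 3 1-(hex-5-en-1-yl)-4-iodo-1H-pyrrole-2-carbaldehyde; 4 methyl 2-(bromomethyl)acrylate
Product: 6 (S)-5-[1-(hex-5-en-1-yl)-4-iodo-1H-pyrrol-2-yl]-3-methylenedihydrofuran-2(3H)-one, via trimethylsilyl ether of the homoallylic alcohol 5 (not isolated)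
Conditions: CrCl2 (10 mol%), chiral tridentate 1,8-bis(4-isopropyl-4,5-dihydrooxazol-2-yl)-9H-carbazole ligand (12 mol%), Mn powder, TMSCl, THF, rt; then Bu4NF/AcOH, THF, 0 °C to rt
Reagents that add atoms: none
Why: Catalytic asymmetric Nozaki–Hiyama–Kishi 2-(alkoxycarbonyl)allylation: divalent chromium (recycled by Mn, with the aryl iodide and terminal alkene inert in the absence of nickel) turns the allyl bromide into a ligand-bound allylchromium that adds to one aldehyde face through a closed transition state to set the (S) carbinol, and buffered fluoride then frees the alcohol, which lactonises onto the ester without the acid that would ionise a pyrrol-2-yl carbinol.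

Step 3
Reactants: 6 (S)-5-[1-(hex-5-en-1-yl)-4-iodo-1H-pyrrol-2-yl]-3-methylenedihydrofuran-2(3H)-one
Product: 7 (3S,5S)-5-[1-(hex-5-en-1-yl)-4-iodo-1H-pyrrol-2-yl]-3-methyldihydrofuran-2(3H)-one
Conditions: Cu(OAc)2·H2O (5 mol%), 1,2-bis(diphenylphosphino)benzene (5 mol%), (EtO)2MeSiH, t-BuOH, toluene, rt
Reagents that add atoms: none
Why: Ligated copper hydride conjugate reduction should touch only the conjugated exocyclic methylene (isolated alkene and aryl iodide survive), and protonation of the copper enolate by t-BuOH on the face away from the γ-pyrrolyl group should place the methyl cis to it, which is also the thermodynamic arrangement.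

Step 4
Reactants: 7 (3S,5S)-5-[1-(hex-5-en-1-yl)-4-iodo-1H-pyrrol-2-yl]-3-methyldihydrofuran-2(3H)-one
Product: 8 1-(hex-5-en-1-yl)-5-[(2S,4S)-4-methyl-5-oxotetrahydrofuran-2-yl]-1H-pyrrole-3-carbaldehyde
Conditions: Pd(PPh3)4 (5 mol%), CO (1 atm), Bu3SnH (slow addition), THF, 50 °C
Reagents that add atoms: carbon monoxide, [C-]#[O+]
Why: Palladium-catalysed reductive carbonylation of the aryl iodide (oxidative addition to zerovalent palladium, CO insertion, hydride transfer from the stannane) should give the aldehyde under neutral conditions that spare the lactone and its stereocentres, slow stannane addition suppressing simple deiodination.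

Step 5
Reactants: 8 1-(hex-5-en-1-yl)-5-[(2S,4S)-4-methyl-5-oxotetrahydrofuran-2-yl]-1H-pyrrole-3-carbaldehyde; 9 methyl propiolate
Product: 11 methyl 2-{hydroxy[1-(hex-5-en-1-yl)-5-((2S,4S)-4-methyl-5-oxotetrahydrofuran-2-yl)-1H-pyrrol-3-yl]methyl}acrylate (both carbinol epimers), via vinylalane 10 (not isolated)
Conditions: i-Bu2AlH, N-methylmorpholine N-oxide, THF, 0 °C (9 to 10); then 8, 0 °C to rt; aq. potassium sodium tartrate work-up
Reagents that add atoms: none
Why: Hydroalumination of the propiolate gives the α-alumino acrylate 10, which adds 1,2 to the aldehyde to give the Morita–Baylis–Hillman-type adduct that the amine-catalysed variant would form only sluggishly from this electron-rich aldehyde; the new carbinol centre is uncontrolled and is erased in step 7.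

Step 6
Reactants: 11 methyl 2-{hydroxy[1-(hex-5-en-1-yl)-5-((2S,4S)-4-methyl-5-oxotetrahydrofuran-2-yl)-1H-pyrrol-3-yl]methyl}acrylate
Product: 12 methyl 2-{acetoxy[1-(hex-5-en-1-yl)-5-((2S,4S)-4-methyl-5-oxotetrahydrofuran-2-yl)-1H-pyrrol-3-yl]methyl}acrylate
Conditions: Ac2O, Et3N, DMAP (cat.), CH2Cl2, 0 °C
Reagents that add atoms: acetic anhydride, CC(=O)OC(C)=O
Why: DMAP-catalysed acetylation under basic conditions avoids acid-induced ionisation at the pyrrolylic carbon; should the acetate transpose to the primary allylic isomer, both isomers converge in step 7.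

Step 7
Reactants: 12 methyl 2-{acetoxy[1-(hex-5-en-1-yl)-5-((2S,4S)-4-methyl-5-oxotetrahydrofuran-2-yl)-1H-pyrrol-3-yl]methyl}acrylate
Product: 13 methyl (E)-3-[1-(hex-5-en-1-yl)-5-((2S,4S)-4-methyl-5-oxotetrahydrofuran-2-yl)-1H-pyrrol-3-yl]-2-[(4,4,5,5-tetramethyl-1,3,2-dioxaborolan-2-yl)methyl]acrylate
Conditions: Pd2(dba)3 (2.5 mol%), B2pin2, DMSO, 50 °C
Reagents that add atoms: bis(pinacolato)diboron, CC1(C)OB(OC1(C)C)B1OC(C)(C)C(C)(C)O1
Why: Miyaura-type allylic borylation: zerovalent palladium ionises the acetate to a π-allyl complex that is borylated at the unsubstituted terminus, which should give the conjugated allylboronate in the thermodynamically preferred geometry (pyrrole trans to the ester, cis to CH2B).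

Step 8
Reactants: 13 methyl (E)-3-[1-(hex-5-en-1-yl)-5-((2S,4S)-4-methyl-5-oxotetrahydrofuran-2-yl)-1H-pyrrol-3-yl]-2-[(4,4,5,5-tetramethyl-1,3,2-dioxaborolan-2-yl)methyl]acrylate; 14 2-ethylacrolein
Product: 15 methyl (E)-3-{1-[(E)-6-formyloct-5-en-1-yl]-5-[(2S,4S)-4-methyl-5-oxotetrahydrofuran-2-yl]-1H-pyrrol-3-yl}-2-[(4,4,5,5-tetramethyl-1,3,2-dioxaborolan-2-yl)methyl]acrylate
Conditions: second-generation Hoveyda–Grubbs catalyst (5 mol%), 14 (5 equiv), CH2Cl2, 40 °C
Reagents that add atoms: none
Why: Cross-metathesis of the terminal alkene with the 1,1-disubstituted enal should give the (E)-trisubstituted enal, as known for methacrolein; the trisubstituted acrylate alkene is inert and the ester-deactivated allylboronate is expected to ignore the conjugated aldehydes at 40 °C.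

Step 9
Reactants: 15 methyl (E)-3-{1-[(E)-6-formyloct-5-en-1-yl]-5-[(2S,4S)-4-methyl-5-oxotetrahydrofuran-2-yl]-1H-pyrrol-3-yl}-2-[(4,4,5,5-tetramethyl-1,3,2-dioxaborolan-2-yl)methyl]acrylate
Product: 18 tetracyclic α-methylene lactone (target skeleton in which the methyl of the ring-fused lactone is an exocyclic methylene), via azepine aldehyde 16 (not isolated), via pinacolboryl ether 17 (not isolated)
Conditions: 9-amino-9-deoxy-epi-quinidine or 9-amino-9-deoxy-epi-quinine (20 mol%, the pseudo-enantiomer being selected for the (R) azepine methine), CF3CO2H (40 mol%), H2O (2 equiv), toluene (0.02 M), rt; then 60 °C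
Reagents that add atoms: none
Why: The amine forms an iminium ion with the α-ethyl enal, the only free pyrrole α-carbon adds to its β-carbon (Friedel–Crafts conjugate addition) and enamine hydrolysis releases aldehyde 16; only now is an aldehyde held next to the allylboronate, whose γ-carbon adds through a closed six-membered chair transition state to give borate 17, which lactonises onto the cis ester. The closest known reaction types are the iminium-catalysed alkylation of pyrroles and indoles with enals (α-branched enals under primary-amine catalysis, N-tethered pyrroles intramolecularly) and the addition of 2-(alkoxycarbonyl)allylboronates to aldehydes that leads to α-methylene-γ-butyrolactones. Ring closures: azepine by 7-exo-trig attack of the pyrrole carbon on the iminium β-carbon, cyclohexene by 6-exo-trig attack of the allyl γ-carbon on the aldehyde, lactone by 5-exo-trig acyl substitution. Stereocontrol: the azepine methine is set by the chiral amine shielding one iminium face; the alkene geometry (pyrrole cis to CH2B, hence axial in the chair) fixes the O-bearing and pyrrolylic carbons as a cis-fused lactone, and their configuration relative to the azepine methine follows from the aldehyde face on which the azepine methylene is pseudo-equatorial and clear of the axial B–O bond; the ethyl-bearing carbon, epimerisable through the catalyst enamine, is expected to react as the epimer with equatorial ethyl. The step needs α-regioselectivity on the pyrrole, secured by the lactonyl group blocking the other α-position and a tether too short for the β-position, and the right order of events, secured by the 2-ester that slows the allylboronate and by the fact that allylboration before cyclisation would have to close an eleven-membered ring.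

Step 10
Reactants: 18 tetracyclic α-methylene lactone
Product: 19 bisdehydroneotuberostemonine
Conditions: H2 (1 atm), RhCl(PPh3)3 (10 mol%), benzene/EtOH, rt
Reagents that add atoms: none
Why: Homogeneous hydrogenation of the 1,1-disubstituted exocyclic alkene should deliver hydrogen on the convex face of the cis-fused lactone (the face of the two ring-fusion hydrogens, opposite the pyrrole), setting the last methyl-bearing centre, while this catalyst avoids the hydrogenolysis of the pyrrolylic C–O bond and the alkene migration that heterogeneous palladium could cause.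

**Compound list**

1 | 4-iodo-1H-pyrrole-2-carbaldehyde | O=Cc1cc(I)c[nH]1 | starting material
2 | 6-bromohex-1-ene | C=CCCCCBr | starting material
3 | 1-(hex-5-en-1-yl)-4-iodo-1H-pyrrole-2-carbaldehyde | C=CCCCCn1cc(I)cc1C=O | intermediate
4 | methyl 2-(bromomethyl)acrylate | C=C(CBr)C(=O)OC | starting material
5 | methyl (S)-4-[1-(hex-5-en-1-yl)-4-iodo-1H-pyrrol-2-yl]-2-methylene-4-(trimethylsilyloxy)butanoate | C=CCCCCn1cc(I)cc1[C@@H](O[Si](C)(C)C)CC(=C)C(=O)OC | intermediate
6 | (S)-5-[1-(hex-5-en-1-yl)-4-iodo-1H-pyrrol-2-yl]-3-methylenedihydrofuran-2(3H)-one | C=CCCCCn1cc(I)cc1[C@@H]2CC(=C)C(=O)O2 | intermediate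
7 | (3S,5S)-5-[1-(hex-5-en-1-yl)-4-iodo-1H-pyrrol-2-yl]-3-methyldihydrofuran-2(3H)-one (cis) | C=CCCCCn1cc(I)cc1[C@@H]2C[C@H](C)C(=O)O2 | intermediate
8 | 1-(hex-5-en-1-yl)-5-[(2S,4S)-4-methyl-5-oxotetrahydrofuran-2-yl]-1H-pyrrole-3-carbaldehyde | C=CCCCCn1cc(C=O)cc1[C@@H]2C[C@H](C)C(=O)O2 | intermediate
9 | methyl propiolate | C#CC(=O)OC | starting material
10 | diisobutyl[1-(methoxycarbonyl)vinyl]aluminium | C=C([Al](CC(C)C)CC(C)C)C(=O)OC | intermediate
11 | methyl 2-{hydroxy[1-(hex-5-en-1-yl)-5-((2S,4S)-4-methyl-5-oxotetrahydrofuran-2-yl)-1H-pyrrol-3-yl]methyl}acrylate (both carbinol epimers) | C=CCCCCn1cc(C(O)C(=C)C(=O)OC)cc1[C@@H]2C[C@H](C)C(=O)O2 | intermediate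
12 | methyl 2-{acetoxy[1-(hex-5-en-1-yl)-5-((2S,4S)-4-methyl-5-oxotetrahydrofuran-2-yl)-1H-pyrrol-3-yl]methyl}acrylate (both epimers) | C=CCCCCn1cc(C(OC(C)=O)C(=C)C(=O)OC)cc1[C@@H]2C[C@H](C)C(=O)O2 | intermediate
13 | methyl (E)-3-[1-(hex-5-en-1-yl)-5-((2S,4S)-4-methyl-5-oxotetrahydrofuran-2-yl)-1H-pyrrol-3-yl]-2-[(4,4,5,5-tetramethyl-1,3,2-dioxaborolan-2-yl)methyl]acrylate (pyrrole trans to ester) | C=CCCCCn1cc(/C=C(/C(=O)OC)CB3OC(C)(C)C(C)(C)O3)cc1[C@@H]2C[C@H](C)C(=O)O2 | intermediate
14 | 2-ethylacrolein (2-methylidenebutanal) | CCC(=C)C=O | starting material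
15 | methyl (E)-3-{1-[(E)-6-formyloct-5-en-1-yl]-5-[(2S,4S)-4-methyl-5-oxotetrahydrofuran-2-yl]-1H-pyrrol-3-yl}-2-[(4,4,5,5-tetramethyl-1,3,2-dioxaborolan-2-yl)methyl]acrylate | O=C/C(CC)=C/CCCCn1cc(/C=C(/C(=O)OC)CB3OC(C)(C)C(C)(C)O3)cc1[C@@H]2C[C@H](C)C(=O)O2 | intermediate
16 | (R)-2-[(9R)-1-{(E)-2-(methoxycarbonyl)-3-(pinacolboryl)prop-1-enyl}-3-((2S,4S)-4-methyl-5-oxotetrahydrofuran-2-yl)-6,7,8,9-tetrahydro-5H-pyrrolo[1,2-a]azepin-9-yl]butanal (reacting epimer drawn) | O=C[C@H](CC)[C@H]1CCCCn2c1c(/C=C(/C(=O)OC)CB3OC(C)(C)C(C)(C)O3)cc2[C@@H]4C[C@H](C)C(=O)O4 | intermediate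
17 | O-pinacolboryl homoallylic alkoxide: azepine-fused tetrahydroindole with ethyl, OBpin and 1-(methoxycarbonyl)vinyl on three adjacent ring carbons (OBpin cis to both neighbours) | CC[C@H]1[C@@H](OB5OC(C)(C)C(C)(C)O5)[C@@H](C(=C)C(=O)OC)c2cc([C@@H]3C[C@H](C)C(=O)O3)n3c2[C@@H]1CCCC3 | intermediate
18 | tetracyclic α-methylene lactone (target skeleton, exocyclic methylene in place of the fused-lactone methyl, all other centres as in the target) | CC[C@H]1[C@H]2OC(=O)C(=C)[C@H]2c2cc([C@@H]3C[C@H](C)C(=O)O3)n3c2[C@@H]1CCCC3 | intermediate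
19 | bisdehydroneotuberostemonine | CC[C@H]1[C@H]2OC(=O)[C@@H](C)[C@H]2c2cc([C@@H]3C[C@H](C)C(=O)O3)n3c2[C@@H]1CCCC3 | target

**Step count and risks**

Total steps: 10. Longest linear sequence: 10 steps (from 1; compounds 2, 4, 9 and 14 are bought).

Steps most likely to fail:

Step 9. The pyrrole α-carbon is deactivated and flanked by the conjugated acrylate arm and may add too slowly to the iminium ion. Protodeboronation or an untimed, unselective allylboration could then compete, and the facial selectivity of the allylboration and the equilibration at the ethyl-bearing carbon cannot be tuned separately from the first stage. Fallback (silicon in place of boron, stepwise; sets out from 8, returns at 18): Horner–Wadsworth–Emmons olefination of 8 with ethyl 2-(diethoxyphosphoryl)-3-(trimethylsilyl)propanoate (NaH, 1,2-dimethoxyethane) would give the β-(ethoxycarbonyl)allylsilane F1. Cross-metathesis with 14 as in step 8 would give the enal allylsilane F2. The amine-catalysed Friedel–Crafts cyclisation, now run alone on a substrate whose allylsilane tolerates stronger acid co-catalysts and longer times, would give the azepine aldehyde F3. Fluoride-induced intramolecular Hosomi–Sakurai allylation (Bu4NF, THF; BF3·OEt2 as the Lewis-acid variant if the ring fusion comes out trans) would give the hydroxy ester F4, which lactonises to 18.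

Step 8. During the metathesis the allylboronate is exposed to an excess of aldehyde at 40 °C, so intermolecular allylboration, together with slow turnover of the 1,1-disubstituted partner and homodimerisation of the terminal alkene, may erode the material. Fallback (boron introduced last; sets out from 12, returns at 15): cross-metathesis of acetate 12 with 14 under the conditions of step 8 would give the enal acetate F5, and the palladium-catalysed borylation of step 7 applied to F5 would then give 15, taken directly into step 9.

Step 2. The electron-rich pyrrole-2-carbaldehyde may react sluggishly or with low enantioselectivity under the chromium catalysis, and ionisation of the pyrrol-2-yl carbinol during desilylation could erode the configuration. Fallback (transfer-hydrogenative C–C coupling in place of the organochromium addition; sets out from 3, returns at 6): with [Ir(cod)Cl]2, a chiral biaryl bisphosphine, 4-cyano-3-nitrobenzoic acid and Cs2CO3 in THF with i-PrOH as reductant, 3 and methyl 2-{[(tert-butoxycarbonyl)oxy]methyl}acrylate would give, through a cyclometalated π-allyliridium nucleophile, the free hydroxy ester F6, which lactonises under the basic conditions to 6.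

**Further compounds**

F1 | step 9 | ethyl (Z)-3-[1-(hex-5-en-1-yl)-5-((2S,4S)-4-methyl-5-oxotetrahydrofuran-2-yl)-1H-pyrrol-3-yl]-2-[(trimethylsilyl)methyl]acrylate | C=CCCCCn1cc(/C=C(/C(=O)OCC)C[Si](C)(C)C)cc1[C@@H]2C[C@H](C)C(=O)O2
F2 | step 9 | ethyl (Z)-3-{1-[(E)-6-formyloct-5-en-1-yl]-5-[(2S,4S)-4-methyl-5-oxotetrahydrofuran-2-yl]-1H-pyrrol-3-yl}-2-[(trimethylsilyl)methyl]acrylate | O=C/C(CC)=C/CCCCn1cc(/C=C(/C(=O)OCC)C[Si](C)(C)C)cc1[C@@H]2C[C@H](C)C(=O)O2
F3 | step 9 | (R)-2-[(9R)-1-{(Z)-2-(ethoxycarbonyl)-3-(trimethylsilyl)prop-1-enyl}-3-((2S,4S)-4-methyl-5-oxotetrahydrofuran-2-yl)-6,7,8,9-tetrahydro-5H-pyrrolo[1,2-a]azepin-9-yl]butanal | O=C[C@H](CC)[C@H]1CCCCn2c1c(/C=C(/C(=O)OCC)C[Si](C)(C)C)cc2[C@@H]3C[C@H](C)C(=O)O3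
F4 | step 9 | hydroxy ethyl ester: azepine-fused tetrahydroindole with ethyl, OH and 1-(ethoxycarbonyl)vinyl on three adjacent ring carbons (OH cis to both neighbours) | CC[C@H]1[C@@H](O)[C@@H](C(=C)C(=O)OCC)c2cc([C@@H]3C[C@H](C)C(=O)O3)n3c2[C@@H]1CCCC3
F5 | step 8 | methyl 2-{acetoxy[1-((E)-6-formyloct-5-en-1-yl)-5-((2S,4S)-4-methyl-5-oxotetrahydrofuran-2-yl)-1H-pyrrol-3-yl]methyl}acrylate | O=C/C(CC)=C/CCCCn1cc(C(OC(C)=O)C(=C)C(=O)OC)cc1[C@@H]2C[C@H](C)C(=O)O2
F6 | step 2 | methyl (S)-4-hydroxy-4-[1-(hex-5-en-1-yl)-4-iodo-1H-pyrrol-2-yl]-2-methylenebutanoate | C=CCCCCn1cc(I)cc1[C@@H](O)CC(=C)C(=O)OC
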